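**Retrosynthetic overview**
1. Target 18 ⇒ alkyne 17: the side-chain C=O (a C–O bond) is made last, by hydration of a 5-(prop-1-ynyl) group steered by the neighbouring C4=O of chromone B (key step).
2. 17 ⇒ 5-bromochromone 7 (ring system A) + 2-methylchromone 15 (ring system B): the CH2–aryl bond comes from Pd γ-arylation of the vinylogous enolate of 15.
3. 7 ⇒ 4-bromo-2-fluoroanisole: pyranone A is closed first (step 2) through its aryl–O bond, by intramolecular SNAr O-arylation of a 1,3-diketone enolate.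
4. 15 ⇒ 5-bromoresorcinol: pyranone B is closed second (step 4) through O1–C2 by Kostanecki–Robinson cyclodehydration, then Sonogashira coupling with propyne.

Assumption: the target has no stereocentre and no stereogenic double bond, so it is one achiral compound and needs no stereocontrol.

**Step 1**
Reactants: 1 4-bromo-2-fluoroanisole; 2 N-methoxy-N-methylacetamide
Product: 4 1-(6-bromo-2-fluoro-3-methoxyphenyl)ethan-1-one, via aryllithium 3 (not isolated)
Conditions: LDA (1.05 equiv), THF, –78 °C, 1 h; then 2, –78 → –40 °C; 1 M HCl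
Reagents that add atoms: none
Why: Directed ortho-lithiation takes the most acidic C–H (flanked by F and Br) and the Weinreb ketone synthesis stops at the ketone; at –78 °C the aryllithium does not collapse to an aryne.

**Step 2**
Reactants: 4 1-(6-bromo-2-fluoro-3-methoxyphenyl)ethan-1-one; 5 2-methylpropanoyl chloride
Product: 7 5-bromo-8-methoxy-2-(propan-2-yl)-4H-chromen-4-one, via 1,3-diketone 6 (not isolated)
Conditions: MgBr2·OEt2, i-Pr2NEt, CH2Cl2, rt; evaporate; K2CO3, DMF, 100 °C
Reagents that add atoms: none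
Why: Soft-enolisation C-acylation (Claisen type) gives the 1,3-diketone, whose enolate oxygen displaces the ketone-activated ortho-fluoride (intramolecular SNAr O-arylation, F far faster than Br) and closes pyranone A through a C–O bond.

**Step 3**
Reactants: 8 5-bromobenzene-1,3-diol; 9 acetic acid
Product: 10 1-(2-bromo-4,6-dihydroxyphenyl)ethan-1-one
Conditions: AcOH (solvent), ZnCl2 (1.5 equiv), 140 °C
Reagents that add atoms: none
Why: Nencki C-acylation (Friedel–Crafts type) of the resorcinol goes para to one hydroxyl and ortho to the other, as with resorcinol and orcinol, and the chelated o-hydroxy ketone is the stable product.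

**Step 4**
Reactants: 10 1-(2-bromo-4,6-dihydroxyphenyl)ethan-1-one; 11 acetic anhydride
Product: 13 5-bromo-7-hydroxy-2-methyl-4H-chromen-4-one, via 3-acetylchromenyl acetate 12 (not isolated)
Conditions: Ac2O, NaOAc, 170 °C; then 2 M aq. Na2CO3, reflux; HCl to pH 3
Reagents that add atoms: none
Why: Kostanecki–Robinson reaction (O-acetylation, acyl shift, cyclodehydration) closes pyranone B through O1–C2, and hot carbonate then removes the 7-O-acetyl and 3-C-acetyl groups.

**Step 5**
Reactants: 13 5-bromo-7-hydroxy-2-methyl-4H-chromen-4-one; 14 propyne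
Product: 15 7-hydroxy-2-methyl-5-(prop-1-yn-1-yl)-4H-chromen-4-one
Conditions: propyne (1 M in DMF, 3 equiv), PdCl2(PPh3)2 (5 mol %), CuI (10 mol %), Et3N, DMF, 60 °C, sealed tube
Reagents that add atoms: none
Why: Sonogashira coupling of the carbonyl-activated 5-bromide; the free phenol and the pyranone tolerate the conditions, and no water is present to hydrate the new alkyne.

**Step 6**
Reactants: 15 7-hydroxy-2-methyl-5-(prop-1-yn-1-yl)-4H-chromen-4-one; 7 5-bromo-8-methoxy-2-(propan-2-yl)-4H-chromen-4-one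
Product: 17 7-hydroxy-2-{[8-methoxy-4-oxo-2-(propan-2-yl)-4H-chromen-5-yl]methyl}-5-(prop-1-yn-1-yl)-4H-chromen-4-one, via dilithium dienolate 16 (not isolated)
Conditions: 15 (1.2 equiv), LiHMDS (3.2 equiv), THF, –78 → 0 °C; then 7 (1.0 equiv), Pd2(dba)3 (2.5 mol %), XPhos (10 mol %), 60 °C; 1 M HCl
Reagents that add atoms: none
Why: Proposed new method: Pd-catalysed γ-arylation of a 2-methylchromone, in which LiHMDS deprotonates the phenol and the vinylogous 2-methyl group to give the 2-methylene-2H-chromen-4-olate 16, Pd(0)/XPhos inserts into the C–Br bond of 7, the dienolate transmetalates and reductive elimination occurs at the unhindered exocyclic carbon because only this restores the aromatic 4-pyranone (the third equivalent of base holds the more acidic product as its anion and the hindered aryl group disfavours a second arylation); the closest known reaction type is Pd-catalysed γ-arylation of dienolates of unsaturated carbonyl compounds and benzylic arylation of 2-methylazines.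

**Step 7**
Reactants: 17 7-hydroxy-2-{[8-methoxy-4-oxo-2-(propan-2-yl)-4H-chromen-5-yl]methyl}-5-(prop-1-yn-1-yl)-4H-chromen-4-one
Product: 18 7-hydroxy-2-{[8-methoxy-4-oxo-2-(propan-2-yl)-4H-chromen-5-yl]methyl}-5-(2-oxopropyl)-4H-chromen-4-one
Conditions: (JohnPhos)Au(MeCN)SbF6 (5 mol %), 1,4-dioxane/H2O (10:1), 70 °C
Reagents that add atoms: water, O
Why: Proposed new method: chromone-carbonyl-directed alkyne hydration, in which cationic Au(I) activates the alkyne, the adjacent C4=O of chromone B attacks the methyl-bearing alkyne carbon 6-endo-dig to give a fused pyrylium (isochromenylium-type) vinylgold species, and protodeauration followed by water addition reopens the ring so that oxygen ends on the carbon remote from the arene and tautomerisation gives the aryl–CH2–C(=O)CH3 ketone; the closest known reaction type is neighbouring-carbonyl-assisted hydration of o-alkynylaryl ketones, aldehydes and esters, not yet shown with a 4-pyranone carbonyl.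

**Compound list**
1 | 4-bromo-2-fluoro-1-methoxybenzene (4-bromo-2-fluoroanisole) | COc1ccc(Br)cc1F | starting material
2 | N-methoxy-N-methylacetamide | CC(=O)N(C)OC | starting material
3 | (6-bromo-2-fluoro-3-methoxyphenyl)lithium | [Li]c1c(F)c(OC)ccc1Br | intermediate
4 | 1-(6-bromo-2-fluoro-3-methoxyphenyl)ethan-1-one | CC(=O)c1c(F)c(OC)ccc1Br | intermediate
5 | 2-methylpropanoyl chloride | CC(C)C(=O)Cl | starting material
6 | 1-(6-bromo-2-fluoro-3-methoxyphenyl)-4-methylpentane-1,3-dione | CC(C)C(=O)CC(=O)c1c(F)c(OC)ccc1Br | intermediate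
7 | 5-bromo-8-methoxy-2-(propan-2-yl)-4H-chromen-4-one | COc1ccc(Br)c2c(=O)cc(C(C)C)oc12 | intermediate
8 | 5-bromobenzene-1,3-diol | Oc1cc(O)cc(Br)c1 | starting material
9 | acetic acid | CC(=O)O | starting material
10 | 1-(2-bromo-4,6-dihydroxyphenyl)ethan-1-one | CC(=O)c1c(O)cc(O)cc1Br | intermediate
11 | acetic anhydride | CC(=O)OC(C)=O | starting material
12 | 3-acetyl-5-bromo-2-methyl-4-oxo-4H-chromen-7-yl acetate | CC(=O)Oc1cc(Br)c2c(=O)c(C(C)=O)c(C)oc2c1 | intermediate
13 | 5-bromo-7-hydroxy-2-methyl-4H-chromen-4-one | Cc1cc(=O)c2c(Br)cc(O)cc2o1 | intermediate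
14 | propyne | CC#C | starting material
15 | 7-hydroxy-2-methyl-5-(prop-1-yn-1-yl)-4H-chromen-4-one | CC#Cc1cc(O)cc2oc(C)cc(=O)c12 | intermediate
16 | dilithium 2-methylidene-5-(prop-1-yn-1-yl)-2H-chromene-4,7-bis(olate) | [Li+].[Li+].C=C1C=C([O-])c2c(C#CC)cc([O-])cc2O1 | intermediate
17 | 7-hydroxy-2-{[8-methoxy-4-oxo-2-(propan-2-yl)-4H-chromen-5-yl]methyl}-5-(prop-1-yn-1-yl)-4H-chromen-4-one | COc1ccc(Cc2cc(=O)c3c(C#CC)cc(O)cc3o2)c2c(=O)cc(C(C)C)oc12 | intermediate
18 | 7-hydroxy-2-{[8-methoxy-4-oxo-2-(propan-2-yl)-4H-chromen-5-yl]methyl}-5-(2-oxopropyl)-4H-chromen-4-one | COc1ccc(Cc2cc(=O)c3c(CC(C)=O)cc(O)cc3o2)c2c(=O)cc(C(C)C)oc12 | target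

**Step count and risks**
Total steps: 7. Longest linear sequence: 5 (steps 3, 4, 5, 6, 7).

Most likely to fail, first: step 6 (new γ-arylation). Attack at C3, double arylation, or addition of the dienolate to the pyranone of 7 could take over. The fallback uses only known chemistry, sets out from 7 and 10, and returns at 17. Bromide 7 is coupled with the Reformatsky reagent made from tert-butyl bromoacetate and zinc (Pd2(dba)3, XPhos, THF) to give tert-butyl 2-[8-methoxy-4-oxo-2-(propan-2-yl)-4H-chromen-5-yl]acetate F1. TFA in CH2Cl2 then frees 2-[8-methoxy-4-oxo-2-(propan-2-yl)-4H-chromen-5-yl]acetic acid F2. In parallel, 10 undergoes Sonogashira coupling with propyne 14 to give 1-[2,4-dihydroxy-6-(prop-1-yn-1-yl)phenyl]ethan-1-one F3. Its non-chelated 4-hydroxyl is capped with MOMCl and i-Pr2NEt to give 1-[2-hydroxy-4-(methoxymethoxy)-6-(prop-1-yn-1-yl)phenyl]ethan-1-one F4. F2 and F4 are joined with EDC and DMAP to the aryl ester 2-acetyl-5-(methoxymethoxy)-3-(prop-1-yn-1-yl)phenyl 2-[8-methoxy-4-oxo-2-(propan-2-yl)-4H-chromen-5-yl]acetate F5. Baker–Venkataraman rearrangement (KOt-Bu, THF) gives the 1,3-diketone 1-[2-hydroxy-4-(methoxymethoxy)-6-(prop-1-yn-1-yl)phenyl]-4-[8-methoxy-4-oxo-2-(propan-2-yl)-4H-chromen-5-yl]butane-1,3-dione F6. Aqueous HCl in THF at 60 °C cyclodehydrates F6 and removes the MOM group to give 17.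

Second: step 7 (new directed hydration). 5-exo attack would give the propanoyl isomer, and the stabilised pyrylium may open slowly. The fallback sets out from 17 and returns at 18. Semihydrogenation (H2, Lindlar catalyst, quinoline, EtOAc) gives 7-hydroxy-2-{[8-methoxy-4-oxo-2-(propan-2-yl)-4H-chromen-5-yl]methyl}-5-[(1Z)-prop-1-en-1-yl]-4H-chromen-4-one F7. Tsuji–Wacker oxidation (PdCl2, p-benzoquinone, DMF/H2O) of this propenylarene places the ketone on the non-benzylic carbon, as known for propenylbenzenes, and gives 18.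

Third: step 3 (site of ring acylation). Attack at C2 between the two hydroxyls would give the 2,6-dihydroxy isomer. The fallback sets out from 8 and returns at 10. O-Methylation (Me2SO4, K2CO3, acetone) gives 1-bromo-3,5-dimethoxybenzene F8, which can also be bought. Friedel–Crafts acetylation (AcCl, AlCl3, CH2Cl2, 0 °C) goes para to one methoxy group and ortho to bromine, away from the hindered site between the two methoxy groups, and gives 1-(2-bromo-4,6-dimethoxyphenyl)ethan-1-one F9. BBr3 in CH2Cl2 cleaves both ethers to give 10.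

**Further compounds**
F1 | step 6 | tert-butyl 2-[8-methoxy-4-oxo-2-(propan-2-yl)-4H-chromen-5-yl]acetate | COc1ccc(CC(=O)OC(C)(C)C)c2c(=O)cc(C(C)C)oc12
F2 | step 6 | 2-[8-methoxy-4-oxo-2-(propan-2-yl)-4H-chromen-5-yl]acetic acid | COc1ccc(CC(=O)O)c2c(=O)cc(C(C)C)oc12
F3 | step 6 | 1-[2,4-dihydroxy-6-(prop-1-yn-1-yl)phenyl]ethan-1-one | CC#Cc1cc(O)cc(O)c1C(C)=O
F4 | step 6 | 1-[2-hydroxy-4-(methoxymethoxy)-6-(prop-1-yn-1-yl)phenyl]ethan-1-one | CC#Cc1cc(OCOC)cc(O)c1C(C)=O
F5 | step 6 | 2-acetyl-5-(methoxymethoxy)-3-(prop-1-yn-1-yl)phenyl 2-[8-methoxy-4-oxo-2-(propan-2-yl)-4H-chromen-5-yl]acetate | COc1ccc(CC(=O)Oc2cc(OCOC)cc(C#CC)c2C(C)=O)c2c(=O)cc(C(C)C)oc12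
F6 | step 6 | 1-[2-hydroxy-4-(methoxymethoxy)-6-(prop-1-yn-1-yl)phenyl]-4-[8-methoxy-4-oxo-2-(propan-2-yl)-4H-chromen-5-yl]butane-1,3-dione | COc1ccc(CC(=O)CC(=O)c2c(O)cc(OCOC)cc2C#CC)c2c(=O)cc(C(C)C)oc12
F7 | step 7 | 7-hydroxy-2-{[8-methoxy-4-oxo-2-(propan-2-yl)-4H-chromen-5-yl]methyl}-5-[(1Z)-prop-1-en-1-yl]-4H-chromen-4-one | COc1ccc(Cc2cc(=O)c3c(/C=C\C)cc(O)cc3o2)c2c(=O)cc(C(C)C)oc12
F8 | step 3 | 1-bromo-3,5-dimethoxybenzene | COc1cc(OC)cc(Br)c1
F9 | step 3 | 1-(2-bromo-4,6-dimethoxyphenyl)ethan-1-one | COc1cc(OC)c(C(C)=O)c(Br)c1
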